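Millimolar is the unit to hold this flask in: Z is charged at 32 mM, and the hunch that the hotter flask buys more exchange has to be tested against a concentration, not a rate.

| setting | dusk | autumn | winter |
|---|---|---|---|
| Z | 0.032 M | 0.032 M | 0.032 M |
| J | 0.950 equiv | 0.950 equiv | 0.950 equiv |
| temperature | 80 °C | 60 °C | 70 °C |
| time | 25 s | 25 s | 25 s |
    J → G (k1 = 0.040 s⁻¹, Ea1 = 88.0 kJ mol⁻¹)
    L ⇌ D, rate k2*(cs2 - [D]) while solid is left; crystals form when [D] > cs2 (cs2 = 0.51 mM, k2 = 8.5 s⁻¹)
    Z + J → D + X (k3 = 6.7 M⁻¹ s⁻¹, Ea3 = 50.0 kJ mol⁻¹)
    Q + J → D + E (k4 = 39 M⁻¹ s⁻¹, Ea4 = 47.0 kJ mol⁻¹)
    X + J → D + Q (k5 = 0.66 M⁻¹ s⁻¹, Ea5 = 47.0 kJ mol⁻¹)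
    (constants at 60 °C)
- D is meant together with its L
- solid, in amounts per volume of the solution: L
- at 60 °C the constants are as listed, elsewhere as the activation energies make them
- which of these there is most of at the end, counted by the Z in it, dusk (Q / E / X / Z)
- which of these there is most of at the end, counted by the Z in it, autumn (Q / E / X / Z)
- which of these there is most of at the end, counted by the Z in it, winter (Q / E / X / Z)
- how much there is at the end of the one of these that leads, in percent of the Z charged: dusk
- how much there is at the end of the one of these that leads, in percent of the Z charged: autumn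
- how much there is at the end of the one of these that leads, in percent of the Z charged: winter

J is the limiting reagent, charged at 0.950 equiv, and it is drawn on by the exchange on Z and by its own loss to G. Both draws are first order in J, so [J] cancels from their split, and the share going to Z is [Z]/([Z] + K). K, the split concentration, is the [Z] at which both draw J equally, the rate constant of the first step over that of Z + J, an inverse selectivity factor: 13.0 mM at dusk, 8.90 mM in winter, 5.97 mM in autumn. It climbs with temperature, since the loss of J has the higher activation energy, so the hunch looks wrong.

X going on carries a toll. With the concentrations as charged in autumn, Q has a half-life of 0.58 s against 35 s for X, so Q stays small beside X. This reckoning therefore charges two J for each X that leaves, an upper figure, since an X that stops at Q has paid one. Take ρ, the constant of X + J over that of Z + J, as 0.0985 in each flask. Let u be the part of Z exchanged, s the natural log of charged Z over remaining Z, and m = u/s the mean [Z] as a part of the charge. Spending the whole J charge, that charge in parts of Z equals u + sK/[Z] charged + 2ρ(s − u).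

Starting from m = 0.7 and putting the answer back once, u runs 70.3% then 64.8% in autumn, 64.1% then 60.8% in winter, and 57.1% then 56.0% at dusk. X is then u − ρ(s − u): 60.9% in autumn, 57.6% in winter, 53.4% at dusk. The leader comes out as X in autumn, X in winter and X at dusk.

The forecast puts X ahead with 54.3% at dusk, 62% in autumn and 59% in winter, a little above this reckoning, on the ground that “Hotter favours J hydrolysis, so less exchange occurs”.

The simulation has X ahead with 54.4% at dusk, 62.0% in autumn and 59.0% in winter. At the end of dusk, with J at 0% of its charge, [Z] reads 13.8 mM, close to K of 13.0 mM. A neighbouring flask, dusk with 0.240 equiv of J, keeps that K, and the same two rounds give u of 14.4% then 16.5%, so X of 16.4% and Z of 83.5%. That flask ends with Z leading at 83.5% and X at 16.4%.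

Its constants are those of an exercise.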